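**Route outline**

- Retrosynthesis: the two prenyl C=C bonds are cut back to allyl groups (cross metathesis). Then follow the C4–C5 bond between the two adjacent quaternary carbons (cation–enol closure), the C5–acyl bond, the C1–allyl bond, the C1–C8 bond (Dieckmann) and the O6–C5 bond (carboxylate alkylation).
- Forward: (R)-limonene is opened and trimmed to (4R)-4-isopropenylhept-6-enoic acid. The furan-2,4-dione (tetronic acid) ring is built on its carboxyl end first, and the cyclohexanone ring is closed last, across positions 3 and 5 of that lactone.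
- Enabling feature: in the 6-oxabicyclo[3.2.1]octane-7,8-dione, atoms C5–O6–C7–C1–C8 form a fully substituted furan-2,4-dione. Its C5 is an enolisable carbon flanked by the C8 ketone and the acyl group. The gem-dimethyl carbon C4 is the Markovnikov carbon of an isopropenyl group at the end of the C2–C3–C4 arm on C1.
- Stereochemistry: C3 is the limonene stereocentre and the side-chain centre comes from (R)-2-methylbutanoic acid. C1 is set by ligand-controlled Pd allylation (its epimer is a diastereomer and is removed). C5 follows from C1 in the bridging step.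

Key step: step 10

Remark: the sense of induction of the chiral diphosphine on a tetronate cannot be assigned in advance; the (R,R) ligand is written in step 7 and its enantiomer would be used if it favoured the C-3 epimer.

**Step 1**
Reactants: 1 (R)-(+)-limonene
Product: 2 (4R)-limonene 1,2-oxide (both epoxide diastereomers)
Conditions: mCPBA (1.0 equiv), CH2Cl2, 0 °C
Reagents that add atoms: mCPBA (3-chloroperoxybenzoic acid), OOC(=O)c1cccc(Cl)c1
Why: Prilezhaev epoxidation is much faster at the trisubstituted ring alkene than at the 1,1-disubstituted isopropenyl group, and the diastereomer ratio is irrelevant because both epoxide carbons become carbonyls in step 2.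

**Step 2**
Reactants: 2 (4R)-limonene 1,2-oxide
Product: 4 (3R)-6-oxo-3-(prop-1-en-2-yl)heptanal, via limonene-1,2-diol 3 (not isolated)
Conditions: H5IO6, THF/H2O, 0 °C → rt
Reagents that add atoms: water, O
Why: Periodic acid hydrolyses the epoxide and cleaves the resulting vicinal diol (Malaprade cleavage) to the keto aldehyde, while the isopropenyl alkene and the remote, non-epimerisable stereocentre are untouched.

**Step 3**
Reactants: 4 (3R)-6-oxo-3-(prop-1-en-2-yl)heptanal
Product: 5 (5R)-5-(prop-1-en-2-yl)oct-7-en-2-one
Conditions: Ph3PCH3Br, KHMDS, THF, −78 °C (1.0 equiv ylide added to 4)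
Reagents that add atoms: methyltriphenylphosphonium bromide, C[P+](c1ccccc1)(c1ccccc1)c1ccccc1.[Br-]
Why: Wittig methylenation with one equivalent of the non-stabilised ylide at low temperature should take the unhindered aldehyde well ahead of the methyl ketone, turning the aldehyde arm into the allyl placeholder.

**Step 4**
Reactants: 5 (5R)-5-(prop-1-en-2-yl)oct-7-en-2-one
Product: 7 (4R)-4-(prop-1-en-2-yl)hept-6-enoic acid, via tribromomethyl ketone 6 (not isolated)
Conditions: NaOBr (preformed from Br2, NaOH), dioxane/H2O, 0 °C; then HCl
Reagents that add atoms: sodium hydroxide, [Na+].[OH-] (carboxyl oxygen); bromine, BrBr (the three Br of 6 only)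
Why: Haloform reaction: the methyl ketone is brominated exhaustively at CH3 and cleaved by hydroxide to the acid one carbon shorter, and cold preformed alkaline hypobromite without free bromine should spare the two unactivated alkenes.

**Step 5**
Reactants: 7 (4R)-4-(prop-1-en-2-yl)hept-6-enoic acid; 8 methyl bromoacetate
Product: 9 2-methoxy-2-oxoethyl (4R)-4-(prop-1-en-2-yl)hept-6-enoate
Conditions: K2CO3, DMF, rt
Reagents that add atoms: none
Why: SN2 O-alkylation of the carboxylate by the activated α-bromo ester forms the O6–C5 bond and places the glycolate ester 1,5 to the acyl α-carbon.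

**Step 6**
Reactants: 9 2-methoxy-2-oxoethyl (4R)-4-(prop-1-en-2-yl)hept-6-enoate
Product: 10 4-hydroxy-3-[(2S)-2-(prop-1-en-2-yl)pent-4-en-1-yl]furan-2(5H)-one
Conditions: LiHMDS (2.2 equiv), THF, −78 → 0 °C; then 1 M HCl
Reagents that add atoms: none
Why: Dieckmann (intramolecular Claisen) condensation: the acyl α-carbanion adds 5-exo-trig to the glycolate ester carbonyl with loss of methoxide, and deprotonation of the strongly acidic tetronic acid makes the closure irreversible (the side-chain descriptor changes from R to S only through CIP priorities).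

**Step 7**
Reactants: 10 4-hydroxy-3-[(2S)-2-(prop-1-en-2-yl)pent-4-en-1-yl]furan-2(5H)-one; 11 allyl acetate
Product: 12 (3S)-3-(prop-2-en-1-yl)-3-[(2S)-2-(prop-1-en-2-yl)pent-4-en-1-yl]furan-2,4(3H,5H)-dione
Conditions: [Pd(allyl)Cl]2 (2.5 mol %), (R,R)-DACH-phenyl bis(diphenylphosphinobenzamide) ligand (7.5 mol %), Et3N, CH2Cl2, 0 °C → rt
Reagents that add atoms: none
Why: Tsuji–Trost asymmetric allylic alkylation: the soft tetronate attacks the π-allyl complex, any 4-O-allyl ether is a vinylogous allyl ester that Pd(0) re-ionises so material collects as the C-allylated dione, the chiral ligand pocket selects the face of the planar anion and so sets the quaternary centre, and the minor C-3 epimer is a diastereomer that is removed by chromatography.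

**Step 8**
Reactants: 13 (R)-2-methylbutanoic acid
Product: 14 1-[(2R)-2-methylbutanoyl]-1H-benzotriazole
Conditions: 1H-benzotriazole, DCC, CH2Cl2, 0 °C → rt
Reagents that add atoms: 1H-benzotriazole, c1ccc2[nH]nnc2c1
Why: Carbodiimide coupling through the O-acylisourea gives a stable active amide without acid chloride, ketene or amine base, so the α-stereocentre should be kept.

**Step 9**
Reactants: 12 (3S)-3-(prop-2-en-1-yl)-3-[(2S)-2-(prop-1-en-2-yl)pent-4-en-1-yl]furan-2,4(3H,5H)-dione; 14 1-[(2R)-2-methylbutanoyl]-1H-benzotriazole
Product: 15 (3S)-4-hydroxy-5-[(2R)-2-methylbutanoyl]-3-(prop-2-en-1-yl)-3-[(2S)-2-(prop-1-en-2-yl)pent-4-en-1-yl]furan-2(3H)-one (ring enol tautomer)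
Conditions: MgBr2·OEt2, i-Pr2NEt, CH2Cl2, rt; then cold 1 M HCl
Reagents that add atoms: none
Why: Soft-enolisation C-acylation (Mg(II)/amine Claisen-type acylation of a ketone): the C4 ketone can enolise only towards C5 because C3 is quaternary, the magnesium enolate is acylated at carbon, and the product is held as its magnesium β-diketonate, which disfavours O-acylation and avoids a base strong enough to open the β-keto lactone.

**Step 10**
Reactants: 15 (3S)-4-hydroxy-5-[(2R)-2-methylbutanoyl]-3-(prop-2-en-1-yl)-3-[(2S)-2-(prop-1-en-2-yl)pent-4-en-1-yl]furan-2(3H)-one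
Product: 16 (1S,3S,5S)-4,4-dimethyl-5-[(2R)-2-methylbutanoyl]-1,3-di(prop-2-en-1-yl)-6-oxabicyclo[3.2.1]octane-7,8-dione
Conditions: MsOH (2 equiv), CH2Cl2, −10 °C → rt
Reagents that add atoms: none
Why: Proposed new method: the acid protonates only the 1,1-disubstituted alkene in the Markovnikov sense, placing a tertiary cation on the future C4, and the enol carbon C5, α to both the ring ketone C8 and the exocyclic acyl carbonyl, attacks it to join two quaternary carbons and leave a trione that can no longer enolise at C5. The closest known reaction type is the proton-initiated enol–olefin cyclisation of enolised acylphloroglucinol-derived triketones carrying an isopropenyl-terminated chain, which builds bicyclo[3.3.1]nonane-triones; it has not been run on a furan-2,4-dione, where the same donor and acceptor sit 1,3 across a flat five-membered ring. One ring closes, the carbocycle C1–C2–C3–C4–C5–C8, in a 6-(enolendo)-exo-trig mode (6-(enolexo) if the side-chain enol tautomer reacts) through a chair. The one new stereocentre, C5, is dictated by C1, because the three-carbon arm can reach only the enol face on which it is attached, so the bridge is necessarily cis; with the preset C3 centre the allyl group lies equatorial in that chair, as in the target. The step needs selective ionisation (the monosubstituted allyl groups would have to form secondary cations and should stay untouched), C- over O-alkylation (capture by the C8 enol oxygen gives a tertiary-alkyl vinylogous ester that the acid should re-ionise, so material should drain to the C-alkylated product) and retention at C3 (closure through the favoured chair must outpace loss of the C3 proton from the cation).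

**Step 11**
Reactants: 16 (1S,3S,5S)-4,4-dimethyl-5-[(2R)-2-methylbutanoyl]-1,3-di(prop-2-en-1-yl)-6-oxabicyclo[3.2.1]octane-7,8-dione; 17 2-methylbut-2-ene
Product: 18 (1S,3S,5S)-4,4-dimethyl-5-[(2R)-2-methylbutanoyl]-1,3-bis(3-methylbut-2-en-1-yl)-6-oxabicyclo[3.2.1]octane-7,8-dione (CNP0306710.1)
Conditions: Grubbs second-generation catalyst (10 mol %), 2-methylbut-2-ene/CH2Cl2, 40 °C, sealed tube
Reagents that add atoms: none
Why: Double olefin cross metathesis with a large excess of the trisubstituted partner converts both terminal allyl groups into prenyl groups with loss of propene; no stereocentre is touched, and ring-closing metathesis is excluded because both allyl groups are equatorial on the locked chair.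

**Compound list**

1 | (R)-(+)-limonene | CC1=CC[C@@H](CC1)C(C)=C | starting material
2 | (4R)-limonene 1,2-oxide, both epoxide diastereomers | CC12CC[C@H](CC1O2)C(C)=C | intermediate
3 | (1S,2S,4R)-limonene-1,2-diol, the trans-diaxial diol expected from both epoxides | C[C@]1(O)CC[C@H](C[C@@H]1O)C(C)=C | intermediate (not isolated)
4 | (3R)-6-oxo-3-(prop-1-en-2-yl)heptanal | CC(=O)CC[C@H](CC=O)C(C)=C | intermediate
5 | (5R)-5-(prop-1-en-2-yl)oct-7-en-2-one | CC(=O)CC[C@H](CC=C)C(C)=C | intermediate
6 | (5R)-1,1,1-tribromo-5-(prop-1-en-2-yl)oct-7-en-2-one | BrC(Br)(Br)C(=O)CC[C@H](CC=C)C(C)=C | intermediate (not isolated)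
7 | (4R)-4-(prop-1-en-2-yl)hept-6-enoic acid | OC(=O)CC[C@H](CC=C)C(C)=C | intermediate
8 | methyl bromoacetate | COC(=O)CBr | starting material
9 | 2-methoxy-2-oxoethyl (4R)-4-(prop-1-en-2-yl)hept-6-enoate | COC(=O)COC(=O)CC[C@H](CC=C)C(C)=C | intermediate
10 | 4-hydroxy-3-[(2S)-2-(prop-1-en-2-yl)pent-4-en-1-yl]furan-2(5H)-one | OC1=C(C[C@H](CC=C)C(C)=C)C(=O)OC1 | intermediate
11 | allyl acetate | CC(=O)OCC=C | starting material
12 | (3S)-3-(prop-2-en-1-yl)-3-[(2S)-2-(prop-1-en-2-yl)pent-4-en-1-yl]furan-2,4(3H,5H)-dione | O=C1COC(=O)[C@@]1(CC=C)C[C@H](CC=C)C(C)=C | intermediate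
13 | (R)-2-methylbutanoic acid | CC[C@@H](C)C(=O)O | starting material
14 | 1-[(2R)-2-methylbutanoyl]-1H-benzotriazole | CC[C@@H](C)C(=O)n1nnc2ccccc12 | intermediate
15 | (3S)-4-hydroxy-5-[(2R)-2-methylbutanoyl]-3-(prop-2-en-1-yl)-3-[(2S)-2-(prop-1-en-2-yl)pent-4-en-1-yl]furan-2(3H)-one | CC[C@@H](C)C(=O)C1=C(O)[C@](CC=C)(C[C@H](CC=C)C(C)=C)C(=O)O1 | intermediate
16 | (1S,3S,5S)-4,4-dimethyl-5-[(2R)-2-methylbutanoyl]-1,3-di(prop-2-en-1-yl)-6-oxabicyclo[3.2.1]octane-7,8-dione | CC[C@@H](C)C(=O)[C@@]12OC(=O)[C@@](CC=C)(C[C@H](CC=C)C1(C)C)C2=O | intermediate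
17 | 2-methylbut-2-ene | CC=C(C)C | starting material
18 | (1S,3S,5S)-4,4-dimethyl-5-[(2R)-2-methylbutanoyl]-1,3-bis(3-methylbut-2-en-1-yl)-6-oxabicyclo[3.2.1]octane-7,8-dione (CNP0306710.1) | CC[C@@H](C)C(=O)[C@@]12OC(=O)[C@@](CC=C(C)C)(C[C@H](CC=C(C)C)C1(C)C)C2=O | target

**Step count and risks**

Total step count: 11. Longest linear sequence: 10 steps (steps 1–7 and 9–11 from (R)-limonene); step 8 is a one-step branch.

Steps most likely to fail:

1. Step 10 (Proposed new method). What may go wrong:
   - capture of the cation by the C8 enol oxygen may not revert under the acid;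
   - the cation may shed the C3 proton, so that the alkene slides into the tetrasubstituted position and C3 is scrambled on return;
   - prolonged acid may enolise the side-chain ketone and erode its α-centre.

   Fallback (known chemistry): setting out from 15, dry HCl in CH2Cl2 at −78 °C should add in the Markovnikov sense to the isopropenyl group alone and give the tertiary chloride (3S)-3-[(2S)-2-(2-chloropropan-2-yl)pent-4-en-1-yl]-4-hydroxy-5-[(2R)-2-methylbutanoyl]-3-(prop-2-en-1-yl)furan-2(3H)-one F1. AgOTf with 2,6-di-tert-butylpyridine in CH2Cl2 at −40 °C would then abstract chloride, and the enol carbon would be alkylated under buffered, non-equilibrating conditions (silver-assisted tert-alkylation of a 1,3-dicarbonyl enol by a tertiary halide). This returns to the route at 16.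

2. Step 7. What may go wrong:
   - the two flanks of the planar tetronate differ only by a ring oxygen versus a ring CH2, so facial discrimination by the chiral pocket may be poor;
   - O-allylation may compete before it is funnelled to carbon;
   - the two C-3 epimers may separate badly, since their stereocentres are 1,3-related on an open chain.

   Fallback: setting out from 10, condensation with L-valine tert-butyl ester (toluene, cat. TsOH, water removal) would give the enaminolactone tert-butyl N-{5-oxo-4-[(2S)-2-(prop-1-en-2-yl)pent-4-en-1-yl]-2,5-dihydrofuran-3-yl}-L-valinate F2. Deprotonation with LDA in toluene with a donor additive and alkylation with allyl bromide at −78 °C would follow; lithium is held by the auxiliary ester and one face of the aza-enolate is shielded. The facial sense of this auxiliary is known to switch with the additive (THF versus HMPA), so the required configuration should be reachable from the same L-valine. This would give the imino lactone tert-butyl N-{(4S)-5-oxo-4-(prop-2-en-1-yl)-4-[(2S)-2-(prop-1-en-2-yl)pent-4-en-1-yl]dihydrofuran-3(2H)-ylidene}-L-valinate F3, and mild aqueous acid (AcOH, NaOAc, THF/H2O) would release 12. Any residual epimer would be removed after step 10, where the two differ as rigid bicycles.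

3. Step 6. What may go wrong: the glycolate methylene is the more acidic site, so the base may deprotonate there and trigger a 1,2-acyl shift (Chan-type rearrangement) or ester cleavage instead of the Claisen ring closure.

   Fallback: setting out from 7, esterification (MeI, K2CO3, DMF) would give methyl (4R)-4-(prop-1-en-2-yl)hept-6-enoate F4. Its lithium enolate (LDA, THF, −78 °C), formed at the only α-CH2, would be C-acylated with acetoxyacetyl chloride to methyl 4-acetoxy-3-oxo-2-[(2S)-2-(prop-1-en-2-yl)pent-4-en-1-yl]butanoate F5. HCl in MeOH would then remove the acetate, and the freed hydroxyl would lactonise onto the methyl ester to return to the route at 10.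

**Further compounds**

F1 | step 10 | (3S)-3-[(2S)-2-(2-chloropropan-2-yl)pent-4-en-1-yl]-4-hydroxy-5-[(2R)-2-methylbutanoyl]-3-(prop-2-en-1-yl)furan-2(3H)-one | CC[C@@H](C)C(=O)C1=C(O)[C@](CC=C)(C[C@H](CC=C)C(C)(C)Cl)C(=O)O1
F2 | step 7 | tert-butyl N-{5-oxo-4-[(2S)-2-(prop-1-en-2-yl)pent-4-en-1-yl]-2,5-dihydrofuran-3-yl}-L-valinate | CC(C)[C@H](NC1=C(C[C@H](CC=C)C(C)=C)C(=O)OC1)C(=O)OC(C)(C)C
F3 | step 7 | tert-butyl N-{(4S)-5-oxo-4-(prop-2-en-1-yl)-4-[(2S)-2-(prop-1-en-2-yl)pent-4-en-1-yl]dihydrofuran-3(2H)-ylidene}-L-valinate | CC(C)[C@H](N=C1COC(=O)[C@@]1(CC=C)C[C@H](CC=C)C(C)=C)C(=O)OC(C)(C)C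
F4 | step 6 | methyl (4R)-4-(prop-1-en-2-yl)hept-6-enoate | COC(=O)CC[C@H](CC=C)C(C)=C
F5 | step 6 | methyl 4-acetoxy-3-oxo-2-[(2S)-2-(prop-1-en-2-yl)pent-4-en-1-yl]butanoate | COC(=O)C(C[C@H](CC=C)C(C)=C)C(=O)COC(C)=O
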